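**Retrosynthetic overview**

1. Numbering (elemane type): ring = C5 [CH–C4(=C3H2)C15H2OH] – C6 (OH) – C7 [CH–C11(=C13H2)C12O2H] – C8 (O-acyl) – C9H2 – C10 (C14H3, C1H=C2H2). The acid is unveiled late by chlorite oxidation of a C12 enal, and the C8 ester by Yamaguchi coupling with (Z)-4-acetoxy-2-methylbut-2-enoic acid.
2. Key disconnection C6–C7: the unit C6(OH)–C7H–C11(=C13H2) of the cyclohexane is a trans-2-(alk-1-en-2-yl)cyclohexanol, a homoallylic alcohol. This is the retron of a type 1 carbonyl-ene closure of an acyclic C6 aldehyde onto a Z-alkene C7=C11(C13H3)(C12H2OSi). C12 is kept at the alcohol level so that the ene partner is electron-rich.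
3. The aldehyde comes from an enantioselective Ireland–Claisen rearrangement (C5–C10 bond; quaternary C10 and C5) of an allylic ester built from an oxidised geraniol and 3-(silyloxymethyl)but-3-enoic acid.
4. The allylic alcohol comes from a catalytic asymmetric vinylogous Mukaiyama aldol (C8–C9 bond, C8 stereocentre) between a Z-enal made from propargyl alcohol and a senecioate dienol ether.
5. Ring order: one ring only, the cyclohexane, closed in step 14. Stereocentres: C8 in step 5, C5/C10 in step 11, C6/C7 in step 14.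

Key step: step 14

Assumption: the absolute sense of the two reagent-controlled steps is written as expected from the accepted transition-state models (Si-face addition with the S,S bis-phosphoramide in step 5; the 2S,3R acid with the S,S boron controller in step 11); if a pilot run shows the opposite sense, the enantiomeric reagent is used with no other change.

**Route**

Step 1
Reactants: 1 prop-2-yn-1-ol
Product: 3 (2Z)-3-iodo-2-methylprop-2-en-1-ol, via alkenylmagnesium alkoxide 2 (not isolated)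
Conditions: MeMgBr (2.5 equiv), CuI (10 mol %), THF, −10 °C → rt; then I2, −10 °C
Reagents that add atoms: methylmagnesium bromide (C[Mg]Br); iodine (II)
Why: Copper-catalysed anti-carbomagnesiation of the propargylic alkoxide puts methyl on the internal carbon and magnesium on the terminus cis to CH2O (five-membered chelate), and iodinolysis with retention gives the Z-iodide that later fixes the C7=C11 geometry.

Step 2
Reactants: 3 (2Z)-3-iodo-2-methylprop-2-en-1-ol
Product: 4 tert-butyl{[(2Z)-3-iodo-2-methylprop-2-en-1-yl]oxy}dimethylsilane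
Conditions: TBSCl, imidazole, CH2Cl2, 0 °C → rt
Reagents that add atoms: tert-butyldimethylsilyl chloride (CC(C)(C)[Si](C)(C)Cl)
Why: Routine silyl ether formation on a primary allylic alcohol protects O12 for the organolithium and Lewis-acid steps.

Step 3
Reactants: 4 tert-butyl{[(2Z)-3-iodo-2-methylprop-2-en-1-yl]oxy}dimethylsilane
Product: 6 (2Z)-4-{[tert-butyl(dimethyl)silyl]oxy}-3-methylbut-2-enal, via alkenyllithium 5 (not isolated)
Conditions: t-BuLi (2.1 equiv), Et2O, −78 °C; then DMF, −78 → 0 °C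
Reagents that add atoms: N,N-dimethylformamide (CN(C)C=O)
Why: Iodine–lithium exchange proceeds with retention of alkene geometry and the alkenyllithium is formylated by DMF (Bouveault formylation), giving the Z-enal without passing through isomerising conditions.

Step 4
Reactants: 7 methyl 3-methylbut-2-enoate
Product: 9 tert-butyl[(1-methoxy-3-methylbuta-1,3-dien-1-yl)oxy]dimethylsilane, via lithium dienolate 8 (not isolated)
Conditions: LiN(i-Pr)2, THF/DMPU, −78 °C; then TBSCl
Reagents that add atoms: tert-butyldimethylsilyl chloride (CC(C)(C)[Si](C)(C)Cl)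
Why: γ-Deprotonation of the senecioate and O-silylation of the extended enolate give the silyl dienol ether used as vinylogous nucleophile.

Step 5
Reactants: 6 (2Z)-4-{[tert-butyl(dimethyl)silyl]oxy}-3-methylbut-2-enal; 9 tert-butyl[(1-methoxy-3-methylbuta-1,3-dien-1-yl)oxy]dimethylsilane
Product: 10 methyl (2E,5S,6Z)-8-{[tert-butyl(dimethyl)silyl]oxy}-5-hydroxy-3,7-dimethylocta-2,6-dienoate
Conditions: SiCl4 (1.2 equiv), (S,S)-bis-phosphoramide (two N,N′-dimethyl-1,1′-binaphthyl-2,2′-diamine phosphoramide units joined by an N,N′-dimethylpentane-1,5-diamine linker, 5 mol %), i-Pr2NEt (10 mol %), CH2Cl2, −78 °C; aq. NaHCO3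
Reagents that add atoms: none
Why: Catalytic enantioselective vinylogous Mukaiyama aldol addition, in which the Lewis-base-activated trichlorosilyl cation binds the aldehyde, the dienol ether attacks through its γ-carbon (E-enoate) and the chiral phosphoramide directs attack to the Si face, setting C8 as S while the low temperature preserves the Z-alkene.

Step 6
Reactants: 10 methyl (2E,5S,6Z)-8-{[tert-butyl(dimethyl)silyl]oxy}-5-hydroxy-3,7-dimethylocta-2,6-dienoate
Product: 11 methyl (2E,5S,6Z)-8-{[tert-butyl(dimethyl)silyl]oxy}-3,7-dimethyl-5-[(triethylsilyl)oxy]octa-2,6-dienoate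
Conditions: Et3SiCl, imidazole, CH2Cl2, 0 °C
Reagents that add atoms: chlorotriethylsilane (CC[Si](CC)(CC)Cl)
Why: Silylation of the secondary allylic alcohol gives a triethylsilyl ether that is weakly Lewis basic (needed in steps 11 and 14) and more labile than the other silyl ethers (needed in step 16).

Step 7
Reactants: 11 methyl (2E,5S,6Z)-8-{[tert-butyl(dimethyl)silyl]oxy}-3,7-dimethyl-5-[(triethylsilyl)oxy]octa-2,6-dienoate
Product: 12 (2E,5S,6Z)-8-{[tert-butyl(dimethyl)silyl]oxy}-3,7-dimethyl-5-[(triethylsilyl)oxy]octa-2,6-dien-1-ol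
Conditions: i-Bu2AlH (2.2 equiv), CH2Cl2, −78 °C; aq. potassium sodium tartrate
Reagents that add atoms: none
Why: 1,2-Reduction of the enoate by the aluminium hydride gives the E-allylic alcohol without touching the silyl ethers or the alkene geometries.

Step 8
Reactants: 13 2-methylprop-2-en-1-ol
Product: 15 lithium 3-(hydroxymethyl)but-3-enoate, via dilithio dianion 14 (not isolated)
Conditions: n-BuLi (2.2 equiv), TMEDA, Et2O/hexane, 0 °C → rt; then CO2, THF, −78 °C; H2O, aqueous phase freeze-dried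
Reagents that add atoms: n-butyllithium ([Li]CCCC); carbon dioxide (O=C=O)
Why: Double deprotonation of methallyl alcohol (alkoxide-directed allylic lithiation) and carboxylation of the symmetric allyl anion give the C5 acid, kept as its lithium salt so that the γ-hydroxy acid cannot lactonise.

Step 9
Reactants: 15 lithium 3-(hydroxymethyl)but-3-enoate
Product: 17 3-({[tert-butyl(diphenyl)silyl]oxy}methyl)but-3-enoic acid, via bis-silyl derivative 16 (not isolated)
Conditions: TBDPSCl (2.3 equiv), imidazole, DMF, rt; then K2CO3, MeOH/THF/H2O, 0 °C; pH 5 buffer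
Reagents that add atoms: tert-butyl(chloro)diphenylsilane (CC(C)(C)[Si](Cl)(c1ccccc1)c1ccccc1)
Why: Exhaustive silylation followed by selective solvolysis of the labile silyl ester leaves the robust primary silyl ether on O15, and the carboxylate form protects the β,γ-alkene from conjugation.

Step 10
Reactants: 12 (2E,5S,6Z)-8-{[tert-butyl(dimethyl)silyl]oxy}-3,7-dimethyl-5-[(triethylsilyl)oxy]octa-2,6-dien-1-ol; 17 3-({[tert-butyl(diphenyl)silyl]oxy}methyl)but-3-enoic acid
Product: 18 (2E,5S,6Z)-8-{[tert-butyl(dimethyl)silyl]oxy}-3,7-dimethyl-5-[(triethylsilyl)oxy]octa-2,6-dien-1-yl 3-({[tert-butyl(diphenyl)silyl]oxy}methyl)but-3-enoate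
Conditions: EDC·HCl, DMAP (10 mol %), CH2Cl2, 0 °C
Reagents that add atoms: none
Why: Carbodiimide (Steglich) esterification of the only free hydroxyl, run cold with little DMAP so that the β,γ-unsaturated acyl group does not slip into conjugation.

Step 11
Reactants: 18 (2E,5S,6Z)-8-{[tert-butyl(dimethyl)silyl]oxy}-3,7-dimethyl-5-[(triethylsilyl)oxy]octa-2,6-dien-1-yl 3-({[tert-butyl(diphenyl)silyl]oxy}methyl)but-3-enoate
Product: 20 (2S,3R,5S,6Z)-8-{[tert-butyl(dimethyl)silyl]oxy}-2-(3-{[tert-butyl(diphenyl)silyl]oxy}prop-1-en-2-yl)-3-ethenyl-3,7-dimethyl-5-[(triethylsilyl)oxy]oct-6-enoic acid, via boron ketene acetal 19 (not isolated)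
Conditions: (4S,5S)-2-bromo-4,5-diphenyl-1,3-bis{[3,5-bis(trifluoromethyl)phenyl]sulfonyl}-1,3,2-diazaborolidine (1.5 equiv), Et3N (4 equiv), toluene/hexane, −78 °C, then −20 → 4 °C, several days; aqueous work-up
Reagents that add atoms: none
Why: Enantioselective boron-enolate Ireland–Claisen rearrangement, in which the E(O) boron ketene acetal (Et3N, non-polar solvent) and the E-alkene pass through a chair that places C4 and C14 syn along the new C5–C10 bond, while the C2-symmetric sulfonamide controller selects the enolate face and so fixes C5 (S) and the quaternary C10 (R) independently of the remote C8.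

Step 12
Reactants: 20 (2S,3R,5S,6Z)-8-{[tert-butyl(dimethyl)silyl]oxy}-2-(3-{[tert-butyl(diphenyl)silyl]oxy}prop-1-en-2-yl)-3-ethenyl-3,7-dimethyl-5-[(triethylsilyl)oxy]oct-6-enoic acid
Product: 21 (2S,3R,5S,6Z)-8-{[tert-butyl(dimethyl)silyl]oxy}-2-(3-{[tert-butyl(diphenyl)silyl]oxy}prop-1-en-2-yl)-3-ethenyl-3,7-dimethyl-5-[(triethylsilyl)oxy]oct-6-en-1-ol
Conditions: LiAlH4, Et2O, 0 °C; basic aqueous work-up
Reagents that add atoms: none
Why: Hydride reduction of the hindered carboxylic acid to the primary alcohol leaves the silyl ethers and alkenes untouched and does not epimerise C5 (the carboxylate is not enolised).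

Step 13
Reactants: 21 (2S,3R,5S,6Z)-8-{[tert-butyl(dimethyl)silyl]oxy}-2-(3-{[tert-butyl(diphenyl)silyl]oxy}prop-1-en-2-yl)-3-ethenyl-3,7-dimethyl-5-[(triethylsilyl)oxy]oct-6-en-1-ol
Product: 22 (2S,3R,5S,6Z)-8-{[tert-butyl(dimethyl)silyl]oxy}-2-(3-{[tert-butyl(diphenyl)silyl]oxy}prop-1-en-2-yl)-3-ethenyl-3,7-dimethyl-5-[(triethylsilyl)oxy]oct-6-enal
Conditions: DMP, NaHCO3, CH2Cl2, 0 °C → rt
Reagents that add atoms: none
Why: Periodinane oxidation under buffered, base-free conditions gives the β,γ-unsaturated aldehyde without epimerising C5 or moving the C3=C4 alkene into conjugation.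

Step 14
Reactants: 22 (2S,3R,5S,6Z)-8-{[tert-butyl(dimethyl)silyl]oxy}-2-(3-{[tert-butyl(diphenyl)silyl]oxy}prop-1-en-2-yl)-3-ethenyl-3,7-dimethyl-5-[(triethylsilyl)oxy]oct-6-enal
Product: 23 (5S,6R,7S,8S,10R)-12-O-(tert-butyldimethylsilyl)-15-O-(tert-butyldiphenylsilyl)-8-O-(triethylsilyl)elema-1,3,11(13)-triene-6,8,12,15-tetrol
Conditions: Me2AlCl (1.5 equiv), CH2Cl2, −78 → −40 °C; aq. potassium sodium tartrate
Reagents that add atoms: none
Why: Me2AlCl binds the aldehyde oxygen and the cyclohexane closes by a type 1 intramolecular carbonyl-ene reaction: C7 of the electron-rich Z-trisubstituted alkene attacks C6 while a hydrogen of the C13 methyl group passes to the carbonyl oxygen through a six-membered array, so that the C6–C7 bond, the C6 hydroxyl and the exocyclic C11=C13 methylene are created together. The closest known reaction is the Lewis-acid cyclisation of citronellal to isopulegol, which gives the trans-2-isopropenylcyclohexanol through a chair. The ring closes in a 6-exo-trig sense at the carbonyl carbon (C6=O and C7=C11 both exocyclic to the forming ring) through a chair in which the C8 silyloxy group is equatorial with H8 eclipsing the C7=C11 bond (no allylic 1,3-strain with the cis C12H2OSi group) and the C10 methyl is equatorial, whereas the alternative chair would put C8–OSi and C10–CH3 syn-diaxial and press the silyloxy group against C12. In that chair the alkene face is fixed, which sets C7 with its side chain equatorial (trans to O8), and the Lewis-acid-bound carbonyl oxygen lies equatorial, away from the axial C10 vinyl group, which sets C6 with OH trans to the C7 side chain and cis to the C5 substituent as the target requires. The step needs hydrogen transfer from C13 and not from C12, which the Z geometry secures by placing the C13 methyl (trans to C8) under the carbonyl oxygen, and it needs the aldehyde to choose this alkene, which is secured because the vinyl group has no allylic hydrogen and the C3=C4 alkene is too close to C6. Me2AlCl also removes protons as methane, which suppresses ionisation of the allylic silyl ethers and other cationic side paths.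

Step 15
Reactants: 23 (5S,6R,7S,8S,10R)-12-O-(tert-butyldimethylsilyl)-15-O-(tert-butyldiphenylsilyl)-8-O-(triethylsilyl)elema-1,3,11(13)-triene-6,8,12,15-tetrol
Product: 24 (5S,6R,7R,8S,10R)-6,12-bis-O-(tert-butyldimethylsilyl)-15-O-(tert-butyldiphenylsilyl)-8-O-(triethylsilyl)elema-1,3,11(13)-triene-6,8,12,15-tetrol
Conditions: TBSOTf, 2,6-lutidine, CH2Cl2, −78 → 0 °C
Reagents that add atoms: tert-butyldimethylsilyl trifluoromethanesulfonate (CC(C)(C)[Si](C)(C)OS(=O)(=O)C(F)(F)F)
Why: The silyl triflate silylates the hindered C6 hydroxyl, which must be masked during acylation of O8 and during oxidation of C12 (a free O6 would trap the C12 aldehyde as a lactol and lead to the 6,12-lactone).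

Step 16
Reactants: 24 (5S,6R,7R,8S,10R)-6,12-bis-O-(tert-butyldimethylsilyl)-15-O-(tert-butyldiphenylsilyl)-8-O-(triethylsilyl)elema-1,3,11(13)-triene-6,8,12,15-tetrol
Product: 25 (5S,6R,7R,8S,10R)-6,12-bis-O-(tert-butyldimethylsilyl)-15-O-(tert-butyldiphenylsilyl)elema-1,3,11(13)-triene-6,8,12,15-tetrol
Conditions: PPTS (20 mol %), MeOH/CH2Cl2, 0 °C, monitored
Reagents that add atoms: none
Why: Mild acid-catalysed methanolysis removes the triethylsilyl ether much faster than the tert-butyldimethylsilyl and tert-butyldiphenylsilyl ethers, freeing only O8.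

Step 17
Reactants: 26 3-methylfuran-2,5-dione (citraconic anhydride)
Product: 27 (2Z)-2-methylbut-2-ene-1,4-diol
Conditions: LiAlH4, THF, 0 °C → rt; basic aqueous work-up
Reagents that add atoms: none
Why: Hydride reduction of the cyclic anhydride gives the diol with the Z geometry inherited from the ring.

Step 18
Reactants: 27 (2Z)-2-methylbut-2-ene-1,4-diol
Product: 28 (2Z)-4-hydroxy-3-methylbut-2-en-1-yl acetate
Conditions: vinyl acetate (3 equiv), immobilised Candida antarctica lipase B, THF, rt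
Reagents that add atoms: vinyl acetate (C=COC(C)=O)
Why: Lipase-catalysed irreversible transesterification distinguishes the two primary allylic hydroxyls and acetylates the less hindered one, remote from the methyl-bearing carbon.

Step 19
Reactants: 28 (2Z)-4-hydroxy-3-methylbut-2-en-1-yl acetate
Product: 30 (2Z)-4-(acetyloxy)-2-methylbut-2-enoic acid, via enal 29 (not isolated)
Conditions: TEMPO (10 mol %), NaOCl (5 mol %), NaClO2 (2 equiv), MeCN/phosphate buffer (pH 6.7), rt
Reagents that add atoms: sodium chlorite ([Na+].[O-]Cl=O)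
Why: Oxoammonium oxidation of the primary allylic alcohol to the aldehyde and immediate chlorite oxidation to the acid at near-neutral pH keep the labile Z-enal short-lived and the acetate intact, and the acetate blocks lactonisation to the butenolide.

Step 20
Reactants: 30 (2Z)-4-(acetyloxy)-2-methylbut-2-enoic acid; 25 (5S,6R,7R,8S,10R)-6,12-bis-O-(tert-butyldimethylsilyl)-15-O-(tert-butyldiphenylsilyl)elema-1,3,11(13)-triene-6,8,12,15-tetrol
Product: 32 (5S,6R,7R,8S,10R)-8-O-[(2Z)-4-acetoxy-2-methylbut-2-enoyl]-6,12-bis-O-(tert-butyldimethylsilyl)-15-O-(tert-butyldiphenylsilyl)elema-1,3,11(13)-triene-6,8,12,15-tetrol, via mixed anhydride 31 (not isolated)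
Conditions: 2,4,6-trichlorobenzoyl chloride, Et3N, toluene, rt; then 25, toluene, 70 °C (no DMAP)
Reagents that add atoms: none
Why: Yamaguchi esterification of the only free hydroxyl through the mixed anhydride, run without a nucleophilic catalyst as is usual for angelate-type acids, so that the Z-enoate does not isomerise to the E-isomer.

Step 21
Reactants: 32 (5S,6R,7R,8S,10R)-8-O-[(2Z)-4-acetoxy-2-methylbut-2-enoyl]-6,12-bis-O-(tert-butyldimethylsilyl)-15-O-(tert-butyldiphenylsilyl)elema-1,3,11(13)-triene-6,8,12,15-tetrol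
Product: 33 (5S,6R,7R,8S,10R)-8-O-[(2Z)-4-acetoxy-2-methylbut-2-enoyl]-6-O-(tert-butyldimethylsilyl)-15-O-(tert-butyldiphenylsilyl)elema-1,3,11(13)-triene-6,8,12,15-tetrol
Conditions: HF·pyridine, pyridine, THF, 0 °C
Reagents that add atoms: none
Why: Buffered HF·pyridine cleaves the unhindered primary tert-butyldimethylsilyl ether at O12 and spares the flanked secondary silyl ether at O6, the tert-butyldiphenylsilyl ether at O15 and both esters.

Step 22
Reactants: 33 (5S,6R,7R,8S,10R)-8-O-[(2Z)-4-acetoxy-2-methylbut-2-enoyl]-6-O-(tert-butyldimethylsilyl)-15-O-(tert-butyldiphenylsilyl)elema-1,3,11(13)-triene-6,8,12,15-tetrol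
Product: 34 (5S,6R,7R,8S,10R)-8-{[(2Z)-4-acetoxy-2-methylbut-2-enoyl]oxy}-6-[(tert-butyldimethylsilyl)oxy]-15-[(tert-butyldiphenylsilyl)oxy]elema-1,3,11(13)-trien-12-al
Conditions: MnO2 (excess), CH2Cl2, rt
Reagents that add atoms: none
Why: Manganese dioxide oxidises only the free allylic alcohol, giving the 2-substituted acrolein without affecting esters, silyl ethers or C7.

Step 23
Reactants: 34 (5S,6R,7R,8S,10R)-8-{[(2Z)-4-acetoxy-2-methylbut-2-enoyl]oxy}-6-[(tert-butyldimethylsilyl)oxy]-15-[(tert-butyldiphenylsilyl)oxy]elema-1,3,11(13)-trien-12-al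
Product: 35 (5S,6R,7R,8S,10R)-8-{[(2Z)-4-acetoxy-2-methylbut-2-enoyl]oxy}-6-[(tert-butyldimethylsilyl)oxy]-15-[(tert-butyldiphenylsilyl)oxy]elema-1,3,11(13)-trien-12-oic acid
Conditions: NaClO2, NaH2PO4, 2-methylbut-2-ene, t-BuOH/H2O, 0 °C
Reagents that add atoms: sodium chlorite ([Na+].[O-]Cl=O)
Why: Pinnick oxidation converts the enal into the acrylic acid under buffered conditions that leave the acetate, the Z-enoate and the alkenes alone, the alkene scavenger removing hypochlorite.

Step 24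
Reactants: 35 (5S,6R,7R,8S,10R)-8-{[(2Z)-4-acetoxy-2-methylbut-2-enoyl]oxy}-6-[(tert-butyldimethylsilyl)oxy]-15-[(tert-butyldiphenylsilyl)oxy]elema-1,3,11(13)-trien-12-oic acid
Product: 36 (5S,6R,7S,8S,10R)-8-{[(2Z)-4-acetoxy-2-methylbut-2-enoyl]oxy}-6,15-dihydroxyelema-1,3,11(13)-trien-12-oic acid (CNP0261293.4)
Conditions: Bu4NF/AcOH (1:1, excess), THF, rt; pH 4–5 buffer work-up
Reagents that add atoms: none
Why: Acetic-acid-buffered fluoride cleaves both remaining silyl ethers while the acid rests as its carboxylate, which should prevent closure to the 6,12-lactone and spare the two esters.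

**Compound list**

1 | prop-2-yn-1-ol | C#CCO | starting material
2 | bromomagnesium (2Z)-3-(bromomagnesio)-2-methylprop-2-en-1-olate (not isolated) | Br[Mg]/C=C(/C)CO[Mg]Br | intermediate
3 | (2Z)-3-iodo-2-methylprop-2-en-1-ol | I/C=C(/C)CO | intermediate
4 | tert-butyl{[(2Z)-3-iodo-2-methylprop-2-en-1-yl]oxy}dimethylsilane | I/C=C(/C)CO[Si](C)(C)C(C)(C)C | intermediate
5 | [(1Z)-3-{[tert-butyl(dimethyl)silyl]oxy}-2-methylprop-1-en-1-yl]lithium (not isolated) | [Li]/C=C(/C)CO[Si](C)(C)C(C)(C)C | intermediate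
6 | (2Z)-4-{[tert-butyl(dimethyl)silyl]oxy}-3-methylbut-2-enal | O=C/C=C(/C)CO[Si](C)(C)C(C)(C)C | intermediate
7 | methyl 3-methylbut-2-enoate | COC(=O)C=C(C)C | starting material
8 | lithium 1-methoxy-3-methylbuta-1,3-dien-1-olate (not isolated) | [Li]OC(OC)=CC(C)=C | intermediate
9 | tert-butyl[(1-methoxy-3-methylbuta-1,3-dien-1-yl)oxy]dimethylsilane | COC(O[Si](C)(C)C(C)(C)C)=CC(C)=C | intermediate
10 | methyl (2E,5S,6Z)-8-{[tert-butyl(dimethyl)silyl]oxy}-5-hydroxy-3,7-dimethylocta-2,6-dienoate | COC(=O)/C=C(\C)C[C@H](O)/C=C(/C)CO[Si](C)(C)C(C)(C)C | intermediate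
11 | methyl (2E,5S,6Z)-8-{[tert-butyl(dimethyl)silyl]oxy}-3,7-dimethyl-5-[(triethylsilyl)oxy]octa-2,6-dienoate | COC(=O)/C=C(\C)C[C@H](O[Si](CC)(CC)CC)/C=C(/C)CO[Si](C)(C)C(C)(C)C | intermediate
12 | (2E,5S,6Z)-8-{[tert-butyl(dimethyl)silyl]oxy}-3,7-dimethyl-5-[(triethylsilyl)oxy]octa-2,6-dien-1-ol | OC/C=C(\C)C[C@H](O[Si](CC)(CC)CC)/C=C(/C)CO[Si](C)(C)C(C)(C)C | intermediate
13 | 2-methylprop-2-en-1-ol | C=C(C)CO | starting material
14 | [2-(lithiooxymethyl)prop-2-en-1-yl]lithium (not isolated) | [Li]CC(=C)CO[Li] | intermediate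
15 | lithium 3-(hydroxymethyl)but-3-enoate | [Li+].[O-]C(=O)CC(=C)CO | intermediate
16 | tert-butyl(diphenyl)silyl 3-({[tert-butyl(diphenyl)silyl]oxy}methyl)but-3-enoate (not isolated) | C=C(CO[Si](c1ccccc1)(c1ccccc1)C(C)(C)C)CC(=O)O[Si](c1ccccc1)(c1ccccc1)C(C)(C)C | intermediate
17 | 3-({[tert-butyl(diphenyl)silyl]oxy}methyl)but-3-enoic acid | C=C(CO[Si](c1ccccc1)(c1ccccc1)C(C)(C)C)CC(=O)O | intermediate
18 | (2E,5S,6Z)-8-{[tert-butyl(dimethyl)silyl]oxy}-3,7-dimethyl-5-[(triethylsilyl)oxy]octa-2,6-dien-1-yl 3-({[tert-butyl(diphenyl)silyl]oxy}methyl)but-3-enoate | C=C(CO[Si](c1ccccc1)(c1ccccc1)C(C)(C)C)CC(=O)OC/C=C(\C)C[C@H](O[Si](CC)(CC)CC)/C=C(/C)CO[Si](C)(C)C(C)(C)C | intermediate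
19 | E(O) boron ketene acetal of 18 with the (4S,5S)-diazaborolidine (not isolated) | C=C(CO[Si](c1ccccc1)(c1ccccc1)C(C)(C)C)/C=C(/OB1N(S(=O)(=O)c2cc(cc(c2)C(F)(F)F)C(F)(F)F)[C@@H](c2ccccc2)[C@H](c2ccccc2)N1S(=O)(=O)c1cc(cc(c1)C(F)(F)F)C(F)(F)F)OC/C=C(\C)C[C@H](O[Si](CC)(CC)CC)/C=C(/C)CO[Si](C)(C)C(C)(C)C | intermediate
20 | (2S,3R,5S,6Z)-8-{[tert-butyl(dimethyl)silyl]oxy}-2-(3-{[tert-butyl(diphenyl)silyl]oxy}prop-1-en-2-yl)-3-ethenyl-3,7-dimethyl-5-[(triethylsilyl)oxy]oct-6-enoic acid | C=C[C@@](C)(C[C@H](O[Si](CC)(CC)CC)/C=C(/C)CO[Si](C)(C)C(C)(C)C)[C@H](C(=O)O)C(=C)CO[Si](c1ccccc1)(c1ccccc1)C(C)(C)C | intermediate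
21 | (2S,3R,5S,6Z)-8-{[tert-butyl(dimethyl)silyl]oxy}-2-(3-{[tert-butyl(diphenyl)silyl]oxy}prop-1-en-2-yl)-3-ethenyl-3,7-dimethyl-5-[(triethylsilyl)oxy]oct-6-en-1-ol | C=C[C@@](C)(C[C@H](O[Si](CC)(CC)CC)/C=C(/C)CO[Si](C)(C)C(C)(C)C)[C@H](CO)C(=C)CO[Si](c1ccccc1)(c1ccccc1)C(C)(C)C | intermediate
22 | (2S,3R,5S,6Z)-8-{[tert-butyl(dimethyl)silyl]oxy}-2-(3-{[tert-butyl(diphenyl)silyl]oxy}prop-1-en-2-yl)-3-ethenyl-3,7-dimethyl-5-[(triethylsilyl)oxy]oct-6-enal | C=C[C@@](C)(C[C@H](O[Si](CC)(CC)CC)/C=C(/C)CO[Si](C)(C)C(C)(C)C)[C@H](C=O)C(=C)CO[Si](c1ccccc1)(c1ccccc1)C(C)(C)C | intermediate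
23 | (5S,6R,7S,8S,10R)-12-O-(tert-butyldimethylsilyl)-15-O-(tert-butyldiphenylsilyl)-8-O-(triethylsilyl)elema-1,3,11(13)-triene-6,8,12,15-tetrol | C=C[C@@]1(C)C[C@H](O[Si](CC)(CC)CC)[C@@H](C(=C)CO[Si](C)(C)C(C)(C)C)[C@H](O)[C@@H]1C(=C)CO[Si](c1ccccc1)(c1ccccc1)C(C)(C)C | intermediate
24 | (5S,6R,7R,8S,10R)-6,12-bis-O-(tert-butyldimethylsilyl)-15-O-(tert-butyldiphenylsilyl)-8-O-(triethylsilyl)elema-1,3,11(13)-triene-6,8,12,15-tetrol | C=C[C@@]1(C)C[C@H](O[Si](CC)(CC)CC)[C@@H](C(=C)CO[Si](C)(C)C(C)(C)C)[C@H](O[Si](C)(C)C(C)(C)C)[C@@H]1C(=C)CO[Si](c1ccccc1)(c1ccccc1)C(C)(C)C | intermediate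
25 | (5S,6R,7R,8S,10R)-6,12-bis-O-(tert-butyldimethylsilyl)-15-O-(tert-butyldiphenylsilyl)elema-1,3,11(13)-triene-6,8,12,15-tetrol (free 8-OH) | C=C[C@@]1(C)C[C@H](O)[C@@H](C(=C)CO[Si](C)(C)C(C)(C)C)[C@H](O[Si](C)(C)C(C)(C)C)[C@@H]1C(=C)CO[Si](c1ccccc1)(c1ccccc1)C(C)(C)C | intermediate
26 | 3-methylfuran-2,5-dione (citraconic anhydride) | CC1=CC(=O)OC1=O | starting material
27 | (2Z)-2-methylbut-2-ene-1,4-diol | OC/C=C(/C)CO | intermediate
28 | (2Z)-4-hydroxy-3-methylbut-2-en-1-yl acetate | CC(=O)OC/C=C(/C)CO | intermediate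
29 | (2Z)-3-methyl-4-oxobut-2-en-1-yl acetate (not isolated) | CC(=O)OC/C=C(/C)C=O | intermediate
30 | (2Z)-4-(acetyloxy)-2-methylbut-2-enoic acid | CC(=O)OC/C=C(/C)C(=O)O | intermediate
31 | (2Z)-4-(acetyloxy)-2-methylbut-2-enoic 2,4,6-trichlorobenzoic anhydride (not isolated) | CC(=O)OC/C=C(/C)C(=O)OC(=O)c1c(Cl)cc(Cl)cc1Cl | intermediate
32 | (5S,6R,7R,8S,10R)-8-O-[(2Z)-4-acetoxy-2-methylbut-2-enoyl]-6,12-bis-O-(tert-butyldimethylsilyl)-15-O-(tert-butyldiphenylsilyl)elema-1,3,11(13)-triene-6,8,12,15-tetrol | C=C[C@@]1(C)C[C@H](OC(=O)/C(C)=C\COC(C)=O)[C@@H](C(=C)CO[Si](C)(C)C(C)(C)C)[C@H](O[Si](C)(C)C(C)(C)C)[C@@H]1C(=C)CO[Si](c1ccccc1)(c1ccccc1)C(C)(C)C | intermediate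
33 | (5S,6R,7R,8S,10R)-8-O-[(2Z)-4-acetoxy-2-methylbut-2-enoyl]-6-O-(tert-butyldimethylsilyl)-15-O-(tert-butyldiphenylsilyl)elema-1,3,11(13)-triene-6,8,12,15-tetrol (free 12-OH) | C=C[C@@]1(C)C[C@H](OC(=O)/C(C)=C\COC(C)=O)[C@@H](C(=C)CO)[C@H](O[Si](C)(C)C(C)(C)C)[C@@H]1C(=C)CO[Si](c1ccccc1)(c1ccccc1)C(C)(C)C | intermediate
34 | (5S,6R,7R,8S,10R)-8-{[(2Z)-4-acetoxy-2-methylbut-2-enoyl]oxy}-6-[(tert-butyldimethylsilyl)oxy]-15-[(tert-butyldiphenylsilyl)oxy]elema-1,3,11(13)-trien-12-al | C=C[C@@]1(C)C[C@H](OC(=O)/C(C)=C\COC(C)=O)[C@@H](C(=C)C=O)[C@H](O[Si](C)(C)C(C)(C)C)[C@@H]1C(=C)CO[Si](c1ccccc1)(c1ccccc1)C(C)(C)C | intermediate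
35 | (5S,6R,7R,8S,10R)-8-{[(2Z)-4-acetoxy-2-methylbut-2-enoyl]oxy}-6-[(tert-butyldimethylsilyl)oxy]-15-[(tert-butyldiphenylsilyl)oxy]elema-1,3,11(13)-trien-12-oic acid | C=C[C@@]1(C)C[C@H](OC(=O)/C(C)=C\COC(C)=O)[C@@H](C(=C)C(=O)O)[C@H](O[Si](C)(C)C(C)(C)C)[C@@H]1C(=C)CO[Si](c1ccccc1)(c1ccccc1)C(C)(C)C | intermediate
36 | (5S,6R,7S,8S,10R)-8-{[(2Z)-4-acetoxy-2-methylbut-2-enoyl]oxy}-6,15-dihydroxyelema-1,3,11(13)-trien-12-oic acid (CNP0261293.4) | C=C[C@@]1(C)C[C@H](OC(=O)/C(C)=C\COC(C)=O)[C@@H](C(=C)C(=O)O)[C@H](O)[C@@H]1C(=C)CO | target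

**Step count**

Total step count: 24. Longest linear sequence: 18 steps (1, 2, 3, 5, 6, 7, 10, 11, 12, 13, 14, 15, 16, 20, 21, 22, 23, 24).

**Steps most likely to fail**

Step 14 (ene ring closure). What may go wrong is diversion into cationic pathways (chloride capture at C11, hydrogen transfer from the C12 methylene, ionisation of the allylic C8 silyl ether) or poor discrimination between the two chairs. The fallback sets out from 22 and comes back at 23, using polar allyl-metal chemistry in place of the pericyclic step. Ene-type allylic chlorination of the most electron-rich alkene of 22 with Ca(OCl)2 and solid CO2 in CH2Cl2/H2O at 0 °C (chlorine to C7, double bond moved to C11=C13) would give the secondary allylic chloride F1. CrCl2 in THF would convert it into the allylchromium species F2 (not isolated), which should add through its more substituted terminus C7 to the C6 aldehyde in an intramolecular Nozaki–Hiyama–Kishi-type allylation through a closed chair, anti-selective, to give 23.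

Step 11 (Ireland–Claisen). What may go wrong is loss of control over enolate geometry or face with the boron controller, or a rearrangement at the congested C10 so slow that the Lewis-acidic boron erodes the silyl ethers. The fallback sets out from 18 and comes back at 20, giving up absolute control in favour of separation. Enolisation with LiN(i-Pr)2 in THF at −78 °C and O-silylation with Me3SiCl would give the trimethylsilyl ketene acetal F3, which on warming to room temperature should rearrange through the same chair (classical Ireland–Claisen, relative C5/C10 configuration still fixed by enolate and alkene geometry) to the trimethylsilyl ester F4 and its diastereomer, the trimethylsilyl ester F5. Aqueous work-up would give 20 together with the (2R,3S) acid F6; the two differ as diastereomers because of the C8 stereocentre and would be separated by chromatography.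

Step 24 (final desilylation). What may go wrong is incomplete cleavage of the hindered C6 silyl ether and, on forcing, loss or migration of the acyl groups or lactonisation of the γ-hydroxy acid. The fallback sets out from 34 and comes back at 36, with the order of events changed so that the acid is formed last. Bu4NF/AcOH in THF on the neutral enal 34 would give the dihydroxy enal F7, which should rest largely as the 6,12-lactol F8. Chlorite oxidation (NaClO2, NaH2PO4, 2-methylbut-2-ene, t-BuOH/H2O) of this pair through its open form would then give 36 directly under buffered conditions.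

Further compounds
F1 | step 14 | (2S,3R,5S)-8-{[tert-butyl(dimethyl)silyl]oxy}-2-(3-{[tert-butyl(diphenyl)silyl]oxy}prop-1-en-2-yl)-6-chloro-3-ethenyl-3-methyl-7-methylidene-5-[(triethylsilyl)oxy]octanal (both C6 epimers) | C=C[C@@](C)(C[C@H](O[Si](CC)(CC)CC)C(Cl)C(=C)CO[Si](C)(C)C(C)(C)C)[C@H](C=O)C(=C)CO[Si](c1ccccc1)(c1ccccc1)C(C)(C)C
F2 | step 14 | allylchromium dichloride species derived from F1 (not isolated) | C=C[C@@](C)(C[C@H](O[Si](CC)(CC)CC)C=C(C[Cr](Cl)Cl)CO[Si](C)(C)C(C)(C)C)[C@H](C=O)C(=C)CO[Si](c1ccccc1)(c1ccccc1)C(C)(C)C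
F3 | step 11 | trimethylsilyl ketene acetal of 18 (E(O) enolate geometry) | C=C(CO[Si](c1ccccc1)(c1ccccc1)C(C)(C)C)/C=C(/O[Si](C)(C)C)OC/C=C(\C)C[C@H](O[Si](CC)(CC)CC)/C=C(/C)CO[Si](C)(C)C(C)(C)C
F4 | step 11 | trimethylsilyl ester of acid 20 | C=C[C@@](C)(C[C@H](O[Si](CC)(CC)CC)/C=C(/C)CO[Si](C)(C)C(C)(C)C)[C@H](C(=O)O[Si](C)(C)C)C(=C)CO[Si](c1ccccc1)(c1ccccc1)C(C)(C)C
F5 | step 11 | trimethylsilyl ester of the (2R,3S,5S,6Z) diastereomer of 20 | C=C[C@](C)(C[C@H](O[Si](CC)(CC)CC)/C=C(/C)CO[Si](C)(C)C(C)(C)C)[C@@H](C(=O)O[Si](C)(C)C)C(=C)CO[Si](c1ccccc1)(c1ccccc1)C(C)(C)C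
F6 | step 11 | (2R,3S,5S,6Z)-8-{[tert-butyl(dimethyl)silyl]oxy}-2-(3-{[tert-butyl(diphenyl)silyl]oxy}prop-1-en-2-yl)-3-ethenyl-3,7-dimethyl-5-[(triethylsilyl)oxy]oct-6-enoic acid | C=C[C@](C)(C[C@H](O[Si](CC)(CC)CC)/C=C(/C)CO[Si](C)(C)C(C)(C)C)[C@@H](C(=O)O)C(=C)CO[Si](c1ccccc1)(c1ccccc1)C(C)(C)C
F7 | step 24 | (5S,6R,7S,8S,10R)-8-{[(2Z)-4-acetoxy-2-methylbut-2-enoyl]oxy}-6,15-dihydroxyelema-1,3,11(13)-trien-12-al | C=C[C@@]1(C)C[C@H](OC(=O)/C(C)=C\COC(C)=O)[C@@H](C(=C)C=O)[C@H](O)[C@@H]1C(=C)CO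
F8 | step 24 | 6,12-lactol of F7 (12-hydroxy-6,12-epoxy form, both C12 epimers) | C=C[C@@]1(C)C[C@H](OC(=O)/C(C)=C\COC(C)=O)[C@H]2C(=C)C(O)O[C@@H]2[C@@H]1C(=C)CO
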